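All runs stem from a simulated flask on assumed constants; scatter was added.

Turn the settings of these flasks one at a time, beginning with a look at what is charged, what was read and what is asked.

| flask | substrate | coupling partner | remark | time |
|---|---|---|---|---|
| alder | 1 M | 0.20 M | run made earlier |  |
| maple | 1 M | 2.2 M | run made earlier |  |
| Monday's | 1.0 M | 1.50 M |  | 40 h |
| Tuesday's | 1.0 M | 2.50 M |  | 40 h |
| Wednesday's | 1.0 M | 0.500 M |  | 40 h |
| Sunday's | 1.0 M | 0.800 M |  | 40 h |
| Saturday's | 1.0 M | 0.400 M |  | 40 h |

| run | time / h | product / % |
|---|---|---|
| alder | 5.00 | 0.5 |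
| alder | 10.0 | 2.4 |
| alder | 15.0 | 2.3 |
| alder | 20.0 | 5.7 |
| alder | 25.0 | 2.6 |
| alder | 30.0 | 4.0 |
| maple | 2.50 | 3.2 |
| maple | 4.00 | 7.0 |
| maple | 6.00 | 10.0 |
| maple | 10.0 | 17.1 |
| maple | 15.0 | 22.9 |
| maple | 30.0 | 38.7 |

(each reading ± 1 percentage point)

- the flasks put in order of amount of product, in percent of the substrate charged, best first, at 40 h (Monday's / Tuesday's / Wednesday's / Sunday's / Saturday's)
- the amount of product, in percent of the substrate charged of the flask you put first, at 40 h
- the amount of product, in percent of the substrate charged of the flask you put last, at 40 h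

- the numbers in the tables scatter with a standard deviation of 1 percentage point

The substrate stands at 1.0 M and the time at 40 h in the five flasks, so the coupling partner is the setting left to turn. By hand, I take the rate of product formation as proportional to the part of the charge not yet product and to c(coupling partner), and I count c(coupling partner) as staying at its charge, the pseudo-first-order view. The fraction of the charge not yet product is then exp(−k × dose), where the dose is c(coupling partner) as charged times the time. The last maple reading, 38.7 % of product after 30.0 h, gives k = 0.00742 M⁻¹ h⁻¹, the dose constant: minus the logarithm of the fraction not yet product, per unit of dose.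

Now I test each turn. Turning the time back to 15.0 h in the maple run, k gives 21.7 %, and 22.9 % was read. Turning the partner down to 0.20 M in the alder run, k gives 4.35 % at 30.0 h, and 4.0 % was read, with a scatter of 1 point. So I rank the flasks by charge. Tuesday's, with 2.50 M, comes first at 52.4 %, and Saturday's, with 0.400 M, comes last at 11.2 %.

The forecast gives Tuesday's > Monday's > Sunday's > Wednesday's > Saturday's, with 52 % (range 46 % to 57 %) and 10.7 % (range 9 % to 13 %), on the ground that “the reaction looks first order in partner”. Its order is mine, and my two figures lie inside its ranges.

The flasks give Tuesday's > Monday's > Sunday's > Wednesday's > Saturday's, with 52.7 % in Tuesday's and 11.7 % in Saturday's.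

    substrate + coupling partner ⇌ intermediate A (K = 1.90 M⁻¹, k = 0.0790 M⁻¹ h⁻¹)
    substrate + coupling partner ⇌ intermediate B (K = 0.240 M⁻¹, k = 0.0520 M⁻¹ h⁻¹)
    substrate ⇌ intermediate C (K = 13.0, k = 0.0340 h⁻¹)
    intermediate C ⇌ intermediate D (K = 1.10, k = 0.0680 h⁻¹)
    coupling partner + intermediate D → product (k = 0.140 M⁻¹ h⁻¹)
    intermediate A → product (k = 0.200 h⁻¹)
    coupling partner ⇌ dormant form (K = 5.50, k = 1.00 h⁻¹)

The dose constant gave 52.4 % for Tuesday's, and for the same flask read at 4.0 d it gives 83.1 %, where the flask holds 81.5 %. Yet the dose counts the whole charge, while free coupling partner in Saturday's stands at 10.2 % of its own charge at 40.0 h. Part of the reason for the low yield of Saturday's is the depletion of coupling partner: with that depletion taken away, Saturday's gives 55.3 % instead of 11.7 %.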